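**Retrosynthetic overview**
1. The C11–C12 bond is cut last: (2E,6E)-farnesyl bromide alkylates the C11 sulfone carbanion of a cis-fused bicyclic 8α-ol, and the sulfone is then reduced off.
2. The C8 carbinol oxygen is a former formyl group (Baeyer–Villiger, retention) and C11 a former ester carbon. The C5 hydrogen of the cis ring fusion comes from a palladium hydride relayed by a C7 acetoxy group that is lost in the same step.
3. Ring B comes from one enantioselective Diels–Alder reaction: diene C10=C5–C6=C7(OAc) (ring A alkene plus acetoxyvinyl arm) and dienophile C8=C9 of ethyl (E)-3-formylcrotonate. It forms C7–C8 and C9–C10 and sets C8, C9, C10 and the relay center C7.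
4. Enabling feature: in ring B (C5–C10) the two-carbon unit C8–C9 is flanked by the four-carbon unit C10–C5–C6–C7, whose central bond C5–C6 can hold the alkene left by a [4+2]. C8 carries methyl plus oxygen (a latent α-methyl enal carbon) and C9 a one-carbon branch (a latent ester).
5. Ring order: ring A is bought with the starting aldehyde; ring B is the only ring formed (step 2).

Key step: step 2

Remark on numbering: labdane-type positions are used (ring A = C1–C5, C10; ring B = C5–C10; C11 is the CH2 on C9); β is the face of the C10 methyl.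
Remark on the target: the SMILES codes a cis ring fusion (H on C5 and methyl on C10 on the same face; 4aR,8aS in naphthalene numbering), with 8α-OH, 8β-CH3 and a 9β side chain; the route is built for exactly this isomer.
Assumption: the (S)-oxazaborolidinium catalyst is taken to add the diene to the Re face of C3 (the formyl-bearing carbon) of the dienophile, the sense expected for 2-substituted enals; if the sense were opposite, the (R)-catalyst, made the same way, would be used.

**Step 1**
Reactants: 1 (2,6,6-trimethylcyclohex-1-en-1-yl)acetaldehyde (β-homocyclocitral)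
Product: 2 (E)-2-(2,6,6-trimethylcyclohex-1-en-1-yl)ethenyl acetate
Conditions: Ac2O, Et3N, DMAP (cat.), THF, 60 °C; chromatography to secure the E isomer
Reagents that add atoms: acetic anhydride CC(=O)OC(C)=O
Why: O-acylation of the dienolate of the β,γ-unsaturated aldehyde (enol acetate formation) should give the conjugated dienyl acetate, the less crowded E geometry being expected to predominate and being the only isomer that can reach the s-cis diene conformation.

**Step 2**
Reactants: 2 (E)-2-(2,6,6-trimethylcyclohex-1-en-1-yl)ethenyl acetate; 3 ethyl (2E)-3-methyl-4-oxobut-2-enoate (ethyl (E)-3-formylcrotonate)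
Product: 4 ethyl (1R,2S,3R,8aR)-3-acetoxy-2-formyl-2,5,5,8a-tetramethyl-1,2,3,5,6,7,8,8a-octahydronaphthalene-1-carboxylate (7α-OAc, 8α-CHO, 8β-CH3, 9β-CO2Et, 10β-CH3, C5=C6)
Conditions: (S)-1-(2-methylphenyl)-3,3-diphenyltetrahydro-1H,3H-pyrrolo[1,2-c][1,3,2]oxazaborole (20 mol %), (CF3SO2)2NH (18 mol %), CH2Cl2, −78 to −20 °C
Reagents that add atoms: none
Why: Lewis-acid-catalysed, concerted but asynchronous [4+2] cycloaddition, i.e. an enantioselective Diels–Alder reaction of a 2-substituted enal bound to a chiral oxazaborolidinium ion, the type known for semicyclic 1-vinylcycloalkene dienes with this formylcrotonate dienophile. Ring B is closed in the six-membered [4+2] mode: the diene C10=C5–C6=C7 adds across C8=C9, the C9–C10 bond running ahead of the C7–C8 bond. The acetoxy donor on C7 makes C10 the nucleophilic terminus and puts the formyl-bearing carbon next to the acetoxy carbon (ortho rule), which also avoids vicinal quaternary carbons at C8 and C10. The boron-bound formyl group lies endo, so 8-CHO and 7-OAc come out cis (both α), and the fixed E geometry of the dienophile then places the C9 ester exo and β, cis to the C8 and C10 methyl groups. The absolute configuration of C8, and through the endo topology that of C7, C9 and the quaternary C10, is set by the catalyst, which leaves the Re face of the formyl-bearing carbon open. The step needs regio-, endo- and face selectivity, secured by the acetoxy group, the doubly activated E-dienophile and its two-point binding (B–O and formyl C–H···O) to the catalyst.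

**Step 3**
Reactants: 4 Diels–Alder adduct (7α-acetoxy-8α-formyl ester, C5=C6)
Product: 5 ethyl (1R,2R,4aR,8aS)-2-formyl-2,5,5,8a-tetramethyl-1,2,4a,5,6,7,8,8a-octahydronaphthalene-1-carboxylate (cis-fused, 5β-H, C6=C7)
Conditions: Pd(OAc)2 (10 mol %), n-Bu3P (40 mol %), HCO2H, Et3N, THF, 65 °C
Reagents that add atoms: none
Why: palladium-catalysed formate hydrogenolysis of an allylic acetate (reductive Tsuji–Trost-type reaction): zerovalent palladium should ionise the pseudoaxial 7α-acetate with inversion to a π-allyl complex on the β face, formate then loses CO2 to give Pd–H, and the hydride passes from the metal to the more substituted terminus C5, so that H enters anti to the leaving group (5β-H, cis to the C10 methyl), the alkene moves to C6=C7 and the C7 oxygen is erased; C4, C8 and C10 carry no hydrogen, so diene formation by β-elimination is excluded.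

**Step 4**
Reactants: 5 cis-fused C6=C7 formyl ester
Product: 6 ethyl (1R,2R,4aR,8aS)-2-formyl-2,5,5,8a-tetramethyldecahydronaphthalene-1-carboxylate
Conditions: H2 (1 atm), 10% Pd/C, EtOAc, rt
Reagents that add atoms: none
Why: heterogeneous hydrogenation of the cis-disubstituted C6=C7 alkene creates no stereocenter and should leave the α-quaternary aldehyde and the ester untouched under these mild conditions.

**Step 5**
Reactants: 6 saturated 8α-formyl ester
Product: 7 ethyl (1R,2R,4aR,8aS)-2-(formyloxy)-2,5,5,8a-tetramethyldecahydronaphthalene-1-carboxylate (8α-formate)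
Conditions: mCPBA (1.5 equiv), Na2HPO4, CH2Cl2, 0 °C to rt
Reagents that add atoms: mCPBA (3-chloroperoxybenzoic acid) OOC(=O)c1cccc(Cl)c1
Why: Baeyer–Villiger oxidation of an α-quaternary aldehyde, in which the tertiary C8 should migrate in preference to hydrogen and with retention, so the 8α-formyl group becomes the 8α-oxygen of the target.

**Step 6**
Reactants: 7 8α-formate ester
Product: 8 (1S,2R,4aR,8aS)-1-(hydroxymethyl)-2,5,5,8a-tetramethyldecahydronaphthalen-2-ol (cis-fused 8α,11-diol)
Conditions: LiAlH4, THF, 0 °C to rt; aqueous NaOH work-up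
Reagents that add atoms: none
Why: hydride reduction should convert the ethyl ester into the C11 primary alcohol and cleave the formate to the tertiary alcohol without touching any stereocenter.

**Step 7**
Reactants: 8 cis-fused 8α,11-diol
Product: 9 (1R,2R,4aR,8aS)-2,5,5,8a-tetramethyl-1-[(phenylsulfanyl)methyl]decahydronaphthalen-2-ol
Conditions: PhSSPh, n-Bu3P, pyridine, 60 °C
Reagents that add atoms: diphenyl disulfide c1ccccc1SSc1ccccc1
Why: phosphine/disulfide sulfenylation (Mitsunobu-type): the primary alcohol is activated as an alkoxyphosphonium ion and displaced by thiophenolate in an SN2 step, while the hindered tertiary alcohol should stay inert.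

**Step 8**
Reactants: 9 hydroxy sulfide
Product: 10 (1R,2R,4aR,8aS)-1-[(benzenesulfonyl)methyl]-2,5,5,8a-tetramethyldecahydronaphthalen-2-ol
Conditions: mCPBA (2.2 equiv), NaHCO3, CH2Cl2, 0 °C
Reagents that add atoms: mCPBA (3-chloroperoxybenzoic acid) OOC(=O)c1cccc(Cl)c1
Why: chemoselective oxidation of sulfide to sulfone, which acidifies C11 for the coupling; the tertiary alcohol and the saturated skeleton are not affected.

**Step 9**
Reactants: 10 hydroxy sulfone; 11 (2E,6E)-farnesyl bromide
Product: 13 (1R,2R,4aR,8aS)-1-[(3E,7E)-1-(benzenesulfonyl)-4,8,12-trimethyltrideca-3,7,11-trien-1-yl]-2,5,5,8a-tetramethyldecahydronaphthalen-2-ol (both C11 epimers), via dilithiated sulfone 12 (not isolated)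
Conditions: n-BuLi (2.1 equiv), THF–DMPU, −78 °C; then 11, −78 to −20 °C; then H2O
Reagents that add atoms: none
Why: double deprotonation (alkoxide, then α-sulfonyl carbanion) followed by SN2 alkylation with the primary allylic bromide (sulfone-mediated prenyl chain coupling) should join C11 to the farnesyl terminus with the E,E geometry kept; the new sulfone-bearing center is uncontrolled and is removed in the next step.

**Step 10**
Reactants: 13 farnesylated hydroxy sulfone
Product: 14 (1R,2R,4aR,8aS)-2,5,5,8a-tetramethyl-1-[(3E,7E)-4,8,12-trimethyltrideca-3,7,11-trien-1-yl]decahydronaphthalen-2-ol (target, CNP0389811.1)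
Conditions: 6% sodium amalgam (Na/Hg), Na2HPO4, MeOH–THF, −20 °C to rt
Reagents that add atoms: none
Why: reductive desulfonylation by electron transfer should replace the C11–S bond by C–H; the sulfone is homoallylic, not allylic, so no alkene shift is expected, the trisubstituted alkenes and the tertiary alcohol are inert, and the C11 stereocenter disappears.

**Compound list**
1 | (2,6,6-trimethylcyclohex-1-en-1-yl)acetaldehyde (β-homocyclocitral) | O=CCC1=C(C)CCCC1(C)C | starting material
2 | (E)-2-(2,6,6-trimethylcyclohex-1-en-1-yl)ethenyl acetate | CC(=O)O/C=C/C1=C(C)CCCC1(C)C | intermediate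
3 | ethyl (2E)-3-methyl-4-oxobut-2-enoate | CCOC(=O)/C=C(\C)C=O | starting material
4 | ethyl (1R,2S,3R,8aR)-3-acetoxy-2-formyl-2,5,5,8a-tetramethyl-1,2,3,5,6,7,8,8a-octahydronaphthalene-1-carboxylate | CCOC(=O)[C@@H]1[C@@]2(C)CCCC(C)(C)C2=C[C@@H](OC(C)=O)[C@@]1(C)C=O | intermediate
5 | ethyl (1R,2R,4aR,8aS)-2-formyl-2,5,5,8a-tetramethyl-1,2,4a,5,6,7,8,8a-octahydronaphthalene-1-carboxylate | CCOC(=O)[C@@H]1[C@@]2(C)CCCC(C)(C)[C@H]2C=C[C@@]1(C)C=O | intermediate
6 | ethyl (1R,2R,4aR,8aS)-2-formyl-2,5,5,8a-tetramethyldecahydronaphthalene-1-carboxylate | CCOC(=O)[C@@H]1[C@@]2(C)CCCC(C)(C)[C@H]2CC[C@@]1(C)C=O | intermediate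
7 | ethyl (1R,2R,4aR,8aS)-2-(formyloxy)-2,5,5,8a-tetramethyldecahydronaphthalene-1-carboxylate | CCOC(=O)[C@@H]1[C@@]2(C)CCCC(C)(C)[C@H]2CC[C@@]1(C)OC=O | intermediate
8 | (1S,2R,4aR,8aS)-1-(hydroxymethyl)-2,5,5,8a-tetramethyldecahydronaphthalen-2-ol | OC[C@@H]1[C@@]2(C)CCCC(C)(C)[C@H]2CC[C@@]1(C)O | intermediate
9 | (1R,2R,4aR,8aS)-2,5,5,8a-tetramethyl-1-[(phenylsulfanyl)methyl]decahydronaphthalen-2-ol | c1ccccc1SC[C@@H]1[C@@]2(C)CCCC(C)(C)[C@H]2CC[C@@]1(C)O | intermediate
10 | (1R,2R,4aR,8aS)-1-[(benzenesulfonyl)methyl]-2,5,5,8a-tetramethyldecahydronaphthalen-2-ol | O=S(=O)(c1ccccc1)C[C@@H]1[C@@]2(C)CCCC(C)(C)[C@H]2CC[C@@]1(C)O | intermediate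
11 | (2E,6E)-1-bromo-3,7,11-trimethyldodeca-2,6,10-triene ((2E,6E)-farnesyl bromide) | CC(C)=CCC/C(C)=C/CC/C(C)=C/CBr | starting material
12 | dilithiated sulfone (lithium alkoxide and α-sulfonyl carbanion of 10), not isolated | [Li+].[Li+].O=S(=O)(c1ccccc1)[CH-][C@@H]1[C@@]2(C)CCCC(C)(C)[C@H]2CC[C@@]1(C)[O-] | intermediate
13 | (1R,2R,4aR,8aS)-1-[(3E,7E)-1-(benzenesulfonyl)-4,8,12-trimethyltrideca-3,7,11-trien-1-yl]-2,5,5,8a-tetramethyldecahydronaphthalen-2-ol (C11 epimers) | CC(C)=CCC/C(C)=C/CC/C(C)=C/CC(S(=O)(=O)c1ccccc1)[C@@H]1[C@@]2(C)CCCC(C)(C)[C@H]2CC[C@@]1(C)O | intermediate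
14 | (1R,2R,4aR,8aS)-2,5,5,8a-tetramethyl-1-[(3E,7E)-4,8,12-trimethyltrideca-3,7,11-trien-1-yl]decahydronaphthalen-2-ol | CC(C)=CCC/C(C)=C/CC/C(C)=C/CC[C@@H]1[C@@]2(C)CCCC(C)(C)[C@H]2CC[C@@]1(C)O | target

**Step count and risks**
Total step count: 10. Longest linear sequence: 10 steps (1 to 14); compounds 3 and 11 are bought.

The three steps most likely to fail:

Step 2. The cycloaddition may be too slow at the temperatures the cationic catalyst tolerates, because the C10 terminus is fully substituted and carries an inside methyl group. The acid may also ionise or oligomerise the dienyl acetate, or the face selectivity may be eroded. The fallback replaces catalyst control by auxiliary control. From 1, O-acylation of the dienolate with (S)-O-methylmandeloyl chloride (Et3N, DMAP) should give the (E)-dienyl (S)-O-methylmandelate F1, whose phenyl ring shields one diene face by π-stacking; the antipodal ester is equally available if the other face must stay open. Cycloaddition of F1 with 3 under an achiral promoter (BF3·OEt2, CH2Cl2, −78 °C) should give, by the same ortho and endo rules, the C7 mandelate analogue of the adduct F2. F2 is submitted as it stands to the step 3 hydrogenolysis, the mandelate serving as leaving group, and the route is rejoined at 5.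

Step 3. The hydride may be delivered to C7 instead of the crowded C5, which returns a C5=C6 alkene and loses the stereochemical relay, or the π-allyl complex may not form on the β face. The fallback uses sigmatropic hydrogen delivery instead of a palladium hydride. From 1, TBSOTf and Et3N should give the silyl dienol ether F3, and cycloaddition with 3 under the step 2 catalyst the 7α-silyloxy adduct F4. HF·pyridine frees the 7α-alcohol F5 without forming the alkoxide, so retro-aldol opening is avoided. Mitsunobu displacement with 2-nitrobenzenesulfonylhydrazide (PPh3, DEAD, THF, −30 °C) inverts C7 to the 7β-sulfonylhydrazide F6. On warming, F6 loses the sulfinic acid to give the allylic diazene F7, whose retro-ene loss of N2 passes hydrogen to the β face of C5 and shifts the alkene to C6=C7, which is 5.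

Step 5. In the peracid adduct, hydrogen may migrate instead of the tertiary carbon, giving the C8 carboxylic acid and no oxygen on C8. The fallback uses a ketone instead of an aldehyde Baeyer–Villiger oxidation. From 6, MeTi(Oi-Pr)3 should add to the aldehyde only, giving the secondary alcohol F8 as an epimer mixture. Dess–Martin periodinane then gives the methyl ketone F9. CF3CO3H (Na2HPO4 buffer) should insert oxygen on the tertiary side with retention to give the 8α-acetate F10. LiAlH4 reduces acetate and ester, and the route is rejoined at 8.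

**Further compounds**
F1 | step 2 | (E)-2-(2,6,6-trimethylcyclohex-1-en-1-yl)ethenyl (S)-2-methoxy-2-phenylacetate | CO[C@@H](c1ccccc1)C(=O)O/C=C/C1=C(C)CCCC1(C)C
F2 | step 2 | ethyl (1R,2S,3R,8aR)-2-formyl-3-{[(S)-2-methoxy-2-phenylacetyl]oxy}-2,5,5,8a-tetramethyl-1,2,3,5,6,7,8,8a-octahydronaphthalene-1-carboxylate | CCOC(=O)[C@@H]1[C@@]2(C)CCCC(C)(C)C2=C[C@@H](OC(=O)[C@@H](OC)c3ccccc3)[C@@]1(C)C=O
F3 | step 3 | tert-butyl(dimethyl){[(E)-2-(2,6,6-trimethylcyclohex-1-en-1-yl)ethenyl]oxy}silane | CC(C)(C)[Si](C)(C)O/C=C/C1=C(C)CCCC1(C)C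
F4 | step 3 | ethyl (1R,2S,3R,8aR)-3-[(tert-butyldimethylsilyl)oxy]-2-formyl-2,5,5,8a-tetramethyl-1,2,3,5,6,7,8,8a-octahydronaphthalene-1-carboxylate | CCOC(=O)[C@@H]1[C@@]2(C)CCCC(C)(C)C2=C[C@@H](O[Si](C)(C)C(C)(C)C)[C@@]1(C)C=O
F5 | step 3 | ethyl (1R,2S,3R,8aR)-2-formyl-3-hydroxy-2,5,5,8a-tetramethyl-1,2,3,5,6,7,8,8a-octahydronaphthalene-1-carboxylate (7α-alcohol) | CCOC(=O)[C@@H]1[C@@]2(C)CCCC(C)(C)C2=C[C@@H](O)[C@@]1(C)C=O
F6 | step 3 | 7β-[1-(2-nitrobenzenesulfonyl)hydrazinyl] analogue of F5 (C7 inverted) | CCOC(=O)[C@@H]1[C@@]2(C)CCCC(C)(C)C2=C[C@H](N(N)S(=O)(=O)c3ccccc3[N+](=O)[O-])[C@@]1(C)C=O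
F7 | step 3 | 7β-diazenyl analogue of F5 (allylic diazene) | CCOC(=O)[C@@H]1[C@@]2(C)CCCC(C)(C)C2=C[C@H](N=N)[C@@]1(C)C=O
F8 | step 5 | ethyl (1R,2R,4aR,8aS)-2-(1-hydroxyethyl)-2,5,5,8a-tetramethyldecahydronaphthalene-1-carboxylate (carbinol epimers) | CCOC(=O)[C@@H]1[C@@]2(C)CCCC(C)(C)[C@H]2CC[C@@]1(C)C(C)O
F9 | step 5 | ethyl (1R,2R,4aR,8aS)-2-acetyl-2,5,5,8a-tetramethyldecahydronaphthalene-1-carboxylate | CCOC(=O)[C@@H]1[C@@]2(C)CCCC(C)(C)[C@H]2CC[C@@]1(C)C(C)=O
F10 | step 5 | ethyl (1R,2R,4aR,8aS)-2-acetoxy-2,5,5,8a-tetramethyldecahydronaphthalene-1-carboxylate | CCOC(=O)[C@@H]1[C@@]2(C)CCCC(C)(C)[C@H]2CC[C@@]1(C)OC(C)=O
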